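In a one-step world, substrate and partner give target one for one. The north-east flask holds 120 mM of substrate against 180 mM of partner, so substrate is the limiting reagent. My first sum therefore put target at 100% of the substrate charged, with 60.0 mM of partner over.

| flask | substrate | partner | free catalyst | time |
|---|---|---|---|---|
| east | 120 mM | 180 mM | 0.600 mM |  |
| south | 60.0 mM | 120 mM | 0.600 mM |  |
| north | 120 mM | 180 mM | 1.80 mM |  |
| north-east | 120 mM | 180 mM | 0.600 mM | 20 min |

| run | time / min | [target] / mM |
|---|---|---|
| east run | 0.71 | 2.6 |
| east run | 1.4 | 7.0 |
| east run | 2.1 | 20.5 |
| east run | 2.9 | 43.4 |
| east run | 3.6 | 59.3 |
| east run | 4.3 | 68.0 |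
| east run | 5.0 | 72.4 |
| south run | 0.71 | 0 |
| south run | 1.4 | 0.6 |
| south run | 2.1 | 2.1 |
| south run | 2.9 | 1.9 |
| south run | 3.6 | 4.6 |
| south run | 4.3 | 5.2 |
| south run | 5.0 | 6.9 |
| north run | 0.71 | 10.5 |
| north run | 1.4 | 25.9 |
| north run | 2.1 | 49.1 |
| north run | 2.9 | 64.9 |
| north run | 3.6 | 72.3 |
| north run | 4.3 | 76.0 |
| north run | 5.0 | 77.0 |

(standard deviation of a reading: 1 mM)

* order of the initial rate in [free catalyst], near the charge of the east run, the rate being that where two percent of its substrate are target
* target in the north-east run at 20 min, as a share of the substrate charged

- Overall: substrate + partner -> target, with free catalyst as catalyst.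
- Constant volume, constant temperature.
- An order is taken over about fifteen percent of the charge, up and down.

The readings spoke against that sum. The east run stood at 72.4 mM and the north run at 77.0 mM at 5.0 min, both flattening below the substrate charge.

So I added one step, a guess that these readings neither proved nor refused: partner also takes target away, one for one. Now the surplus had a use. If both charges react to the end, each surplus partner removes one target, leaving 60.0 mM. I called this substrate charge minus surplus the partner ledger. The added step took my number down to half of the charge, or 50.0%.

Then came the rest: the catalyst and the slow start of the east run. I took these to change when things happen, not the ledger, and that left one question, whether 20 min was long enough. I replaced the unseen curve by its mean. From the last east reading, target had to fall 12.4 mM in 15.0 min, a mean of 0.827 mM min⁻¹. The target of the east run had still been rising by 6.29 mM min⁻¹ over its last interval, which is faster, but that was a rise and gave no speed for the added step, so taking 20 min as long enough was my judgement. I committed to about 50.0%. For the order I made no figure of my own.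

The forecast gave an order of 1 and 65%, on the ground “This points to an equilibrium limit rather than catalyst death”. Its share stood above mine.

The flask gave an order of 0.39 near the east charge and, in the north-east run at 20 min, 51.7%, which is 62.0 mM of target.

    2 free catalyst ⇌ catalyst dimer, settled at all times (403.0 M⁻¹)
    catalyst dimer + substrate + partner → target + catalyst dimer (786.0 M⁻² min⁻¹)
    target + partner → side product (1.386 M⁻¹ min⁻¹)
    substrate + partner + target → 2 target (93.00 M⁻² min⁻¹)

In the east run the catalysed step and the target-fed step turned substrate and partner into target, reaching a quarter of the charge at 2.45 min. Target + partner to side product ran on in the north-east run, and at 20 min target stood 2.01 mM above the ledger, a gap that in this balance equals partner left minus twice substrate left. The north run has the same substrate and partner charges with more free catalyst, and its reading of 77.0 mM stood 17.0 mM above the ledger, so by that reading it still held at least that much partner at 5.0 min.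

The runs were generated by integration with constants of no real substance.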